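**Retrosynthetic overview**

1. Target 26 consists of guaiacyl ring A, benzene ring B fused to dihydrofuran ring C (O1, C2, C3, C3a, C7a) and benzene ring D fused to dihydrofuran ring E (primed locants). The end game only unmasks: tert-butyl cinnamate to allylic alcohol, then three TIPS ethers off.
2. Enabling feature: in ring C and again in ring E the ether oxygen is bonded to an aromatic carbon (C7a, C7a') that lies between the methoxy carbon C7 and the fusion carbon C3a and is reached from the carbinol oxygen through C2–C3–C3a. Both aryl–oxygen bonds (O1–C7a of ring C, O1'–C7a' of ring E) are therefore cut together, back to the open-chain dibromo diol 22.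
3. 22 comes from two Evans syn aldols that draw on one arylacetyl imide 11 in two roles. Its boron enolate 14 adds to aldehyde 13, made from 11 by ozonolysis of the acrylate arm (sets C2', C3'). The arylacetyl imide kept in adduct 15 is then enolised and added to silylated vanillin 17 (sets C2, C3).
4. 11 comes from 2-bromo-3-methoxybenzaldehyde by one-carbon homologation, C5-selective C–H borylation and oxidative Heck coupling with tert-butyl acrylate.
5. Ring order: benzene rings A, B and D are purchased; dihydrofuran rings C and E are closed together, in one operation, in step 13.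

Key step: step 13

Remark: the secondary ozonide 12 is written without configuration at its two new ring carbons, and 23 is written as the isomer in which ring E has closed first (its bromide is para to the electron-poor acrylate arm).

**Route**

Step 1
Reactants: 1 2-bromo-3-methoxybenzaldehyde; 2 methyl (methylthio)methyl sulfoxide
Product: 3 2-bromo-1-methoxy-3-[2-(methylsulfinyl)-2-(methylthio)ethenyl]benzene (E/Z mixture)
Conditions: 2 (1.2 equiv), benzyltrimethylammonium hydroxide (40% in MeOH, 0.3 equiv), THF, reflux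
Reagents that add atoms: none
Why: Knoevenagel-type condensation of the doubly sulfur-activated CH2 group of 2 with the aldehyde should give the ketene dithioacetal S-oxide, a masked arylacetic ester.

Step 2
Reactants: 3 2-bromo-1-methoxy-3-[2-(methylsulfinyl)-2-(methylthio)ethenyl]benzene
Product: 4 ethyl 2-(2-bromo-3-methoxyphenyl)acetate
Conditions: dry HCl (sat.), EtOH, 0 °C → rt
Reagents that add atoms: ethanol, CCO
Why: acid ethanolysis of a ketene dithioacetal S-oxide (C-protonation, addition of ethanol to the sulfur-stabilised cation, loss of both sulfur groups as the disulfide) is the established one-carbon homologation of an aryl aldehyde to an arylacetic ester.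

Step 3
Reactants: 4 ethyl 2-(2-bromo-3-methoxyphenyl)acetate
Product: 5 ethyl 2-[2-bromo-3-methoxy-5-(4,4,5,5-tetramethyl-1,3,2-dioxaborolan-2-yl)phenyl]acetate
Conditions: [Ir(OMe)(cod)]2 (1.5 mol %), 4,4'-di-tert-butyl-2,2'-bipyridine (3 mol %), B2pin2 (1.0 equiv), THF, 80 °C
Reagents that add atoms: bis(pinacolato)diboron, CC1(C)OB(OC1(C)C)B1OC(C)(C)C(C)(C)O1
Why: iridium-catalysed aromatic C–H borylation is sterically controlled, and in this 1,2,3-trisubstituted ring only C5–H has no ortho substituent; aryl bromides are tolerated.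

Step 4
Reactants: 5 ethyl 2-[2-bromo-3-methoxy-5-(4,4,5,5-tetramethyl-1,3,2-dioxaborolan-2-yl)phenyl]acetate; 6 tert-butyl acrylate
Product: 7 tert-butyl (E)-3-[4-bromo-3-(2-ethoxy-2-oxoethyl)-5-methoxyphenyl]prop-2-enoate
Conditions: Pd(OAc)2 (5 mol %), 2,9-dimethyl-1,10-phenanthroline (6 mol %), 6 (2 equiv), O2 (1 atm), DMF, 50 °C
Reagents that add atoms: none
Why: oxidative boron Mizoroki–Heck reaction (transmetalation of the aryl boronate to divalent palladium, syn insertion, β-hydride elimination to the E-enoate, reoxidation of zerovalent palladium by O2); the phosphine-free nitrogen-ligated catalyst should leave the doubly ortho-substituted C–Br bond alone.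

Step 5
Reactants: 7 tert-butyl (E)-3-[4-bromo-3-(2-ethoxy-2-oxoethyl)-5-methoxyphenyl]prop-2-enoate
Product: 8 2-[2-bromo-5-[(E)-3-tert-butoxy-3-oxoprop-1-enyl]-3-methoxyphenyl]acetic acid
Conditions: LiOH·H2O (1.5 equiv), THF/H2O 3:1, 0 °C → rt; then 1 M HCl to pH 3
Reagents that add atoms: lithium hydroxide, [Li+].[OH-]
Why: saponification should cleave the unhindered ethyl ester only, because the tert-butyl cinnamate resists hydroxide at room temperature.

Step 6
Reactants: 8 2-[2-bromo-5-[(E)-3-tert-butoxy-3-oxoprop-1-enyl]-3-methoxyphenyl]acetic acid; 9 (R)-4-benzyl-1,3-oxazolidin-2-one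
Product: 11 (R)-4-benzyl-3-[2-[2-bromo-5-[(E)-3-tert-butoxy-3-oxoprop-1-enyl]-3-methoxyphenyl]acetyl]-1,3-oxazolidin-2-one, via mixed pivalic anhydride 10 (not isolated)
Conditions: t-BuCOCl (1.1 equiv), Et3N (2.5 equiv), THF, −20 °C; then 9 (1.0 equiv), LiCl (1.1 equiv), −20 °C → rt
Reagents that add atoms: none
Why: N-acylation of the oxazolidinone by a mixed pivalic anhydride (LiCl-promoted) should occur at the less hindered arylacetyl carbonyl.

Step 7
Reactants: 11 (R)-4-benzyl-3-[2-[2-bromo-5-[(E)-3-tert-butoxy-3-oxoprop-1-enyl]-3-methoxyphenyl]acetyl]-1,3-oxazolidin-2-one (the portion set aside as the ring B unit)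
Product: 13 (R)-4-benzyl-3-[2-(2-bromo-5-formyl-3-methoxyphenyl)acetyl]-1,3-oxazolidin-2-one, via secondary ozonide 12 (not isolated)
Conditions: O3, CH2Cl2, −78 °C (Sudan Red 7B end-point); then Me2S, −78 °C → rt
Reagents that add atoms: ozone, [O-][O+]=O
Why: ozonolysis with reductive work-up should cleave the only alkene (the acrylate arm) to the aryl aldehyde, and at this stage the molecule holds no electron-rich arene that ozone could attack.

Step 8
Reactants: 11 (R)-4-benzyl-3-[2-[2-bromo-5-[(E)-3-tert-butoxy-3-oxoprop-1-enyl]-3-methoxyphenyl]acetyl]-1,3-oxazolidin-2-one; 13 (R)-4-benzyl-3-[2-(2-bromo-5-formyl-3-methoxyphenyl)acetyl]-1,3-oxazolidin-2-one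
Product: 15 (R)-4-benzyl-3-[(2R,3R)-3-[3-[2-[(R)-4-benzyl-2-oxo-1,3-oxazolidin-3-yl]-2-oxoethyl]-4-bromo-5-methoxyphenyl]-2-[2-bromo-5-[(E)-3-tert-butoxy-3-oxoprop-1-enyl]-3-methoxyphenyl]-3-hydroxypropanoyl]-1,3-oxazolidin-2-one, via dibutylboron Z-enolate 14 (not isolated)
Conditions: 11 (1.3 equiv), Bu2BOTf (1.25 equiv), i-Pr2NEt (1.5 equiv), CH2Cl2, 0 °C; 13 (1.0 equiv), −78 → 0 °C; then pH 7 buffer (KH2PO4/K2HPO4), MeOH, 30% H2O2, 0 °C
Reagents that add atoms: none
Why: Evans syn aldol in which the Z-boron enolate reacts through a Zimmerman–Traxler chair with the carbonyl dipoles opposed and the aldehyde adds to the enolate face away from the benzyl group of the (R)-auxiliary, which sets both new centres as (2R,3R), the syn array that becomes trans-C2'/C3' of ring E; Bu2BOTf is kept below the amount of 11 so that no free boron triflate is left to enolise the arylacetyl imide of 13.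

Step 9
Reactants: 16 vanillin (4-hydroxy-3-methoxybenzaldehyde)
Product: 17 3-methoxy-4-(triisopropylsilyloxy)benzaldehyde
Conditions: i-Pr3SiCl (1.2 equiv), imidazole (2.5 equiv), DMF, rt
Reagents that add atoms: triisopropylsilyl chloride, CC(C)[Si](Cl)(C(C)C)C(C)C
Why: phenol silylation gives a ring A protecting group that should survive boron enolates, hydrides and carbonate base, and leaves with fluoride at the end.

Step 10
Reactants: 15 (the aldol adduct of step 8); 17 3-methoxy-4-(triisopropylsilyloxy)benzaldehyde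
Product: 20 (R)-4-benzyl-3-[(2R,3R)-2-[2-bromo-5-[(1R,2R)-3-[(R)-4-benzyl-2-oxo-1,3-oxazolidin-3-yl]-2-[2-bromo-5-[(E)-3-tert-butoxy-3-oxoprop-1-enyl]-3-methoxyphenyl]-1-hydroxy-3-oxopropyl]-3-methoxyphenyl]-3-hydroxy-3-[3-methoxy-4-(triisopropylsilyloxy)phenyl]propanoyl]-1,3-oxazolidin-2-one, via O-dibutylboryl ether 18 (not isolated), via O-boryl dibutylboron Z-enolate 19 (not isolated)
Conditions: Bu2BOTf (2.3 equiv), i-Pr2NEt (2.8 equiv), CH2Cl2, −78 → 0 °C, 30 min; 17 (1.5 equiv), −78 → 0 °C; then pH 7 buffer (KH2PO4/K2HPO4), MeOH, 30% H2O2, 0 °C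
Reagents that add atoms: none
Why: second Evans syn aldol, in which the first equivalent of Bu2BOTf caps the free hydroxyl as borinate 18 so that it cannot quench an enolate, the second enolises only the unsubstituted arylacetyl imide (the imide that already carries the aldol resists enolisation because its enolate would suffer allylic 1,3-strain between the α-aryl group and the auxiliary), and the same (R)-auxiliary and chair transition state set the new pair as (2R,3R), the syn array that becomes trans-C2/C3 of ring C, independently of the remote centres.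

Step 11
Reactants: 20 (the bis(imide) of step 10)
Product: 21 tert-butyl (E)-3-[4-bromo-3-[(1R,2S)-1-[4-bromo-3-[(1R,2S)-1,3-dihydroxy-1-[3-methoxy-4-(triisopropylsilyloxy)phenyl]propan-2-yl]-5-methoxyphenyl]-1,3-dihydroxypropan-2-yl]-5-methoxyphenyl]prop-2-enoate
Conditions: LiBH4 (5 equiv), MeOH (5 equiv), THF, 0 °C; sat. aq. NH4Cl
Reagents that add atoms: none
Why: LiBH4 should reduce both exocyclic imide carbonyls to CH2OH and release the auxiliary while the tert-butyl enoate is inert; the aryl-bearing carbons change descriptor from R to S by CIP priority only.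

Step 12
Reactants: 21 (the tetraol of step 11)
Product: 22 tert-butyl (E)-3-[4-bromo-3-[(1R,2S)-1-[4-bromo-3-[(1R,2S)-1-hydroxy-1-[3-methoxy-4-(triisopropylsilyloxy)phenyl]-3-(triisopropylsilyloxy)propan-2-yl]-5-methoxyphenyl]-1-hydroxy-3-(triisopropylsilyloxy)propan-2-yl]-5-methoxyphenyl]prop-2-enoate
Conditions: i-Pr3SiCl (2.3 equiv), imidazole (5 equiv), DMF, 0 °C → rt
Reagents that add atoms: triisopropylsilyl chloride, CC(C)[Si](Cl)(C(C)C)C(C)C
Why: the bulky silyl chloride should react with the two primary hydroxyls and leave the two hindered secondary benzylic hydroxyls free, which is the differentiation the key step needs.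

Step 13
Reactants: 22 (the dibromo diol of step 12)
Product: 24 tert-butyl (E)-3-[(2R,3S)-7-methoxy-2-[(2R,3S)-7-methoxy-2-[3-methoxy-4-(triisopropylsilyloxy)phenyl]-3-[(triisopropylsilyloxy)methyl]-2,3-dihydro-1-benzofuran-5-yl]-3-[(triisopropylsilyloxy)methyl]-2,3-dihydro-1-benzofuran-5-yl]prop-2-enoate, via mono-cyclised bromo alcohol 23 (not isolated)
Conditions: CuI (30 mol %), 3,4,7,8-tetramethyl-1,10-phenanthroline (60 mol %), Cs2CO3 (5 equiv), toluene (0.02 M), 110 °C, argon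
Reagents that add atoms: none
Why: Cs2CO3 turns each free secondary benzylic hydroxyl into a phenanthroline-ligated alkoxide of monovalent copper, which activates the C–Br bond of the neighbouring ring (oxidative addition to trivalent copper or its concerted equivalent), and reductive elimination forms the aryl C–O bond; the same event then repeats on the second alkoxide/bromide pair in the same flask, so 23 is only a passing intermediate. The closest known reaction type is the copper-catalysed intramolecular Ullmann O-arylation of 2-(2-bromoaryl)ethanols to 2,3-dihydrobenzofurans. Rings C and E each close in a 5-exo mode: O1 (or O1') attacks the ipso carbon C7a (or C7a') and bromide leaves from outside the new ring. No stereocentre is created: C2/C3 and C2'/C3' come from the two aldols and are retained because neither the carbinol C–O bond nor the C3–H bond is touched, so the syn-aldol relationship becomes trans-2,3 substitution in both rings. The step needs secondary over primary oxygen (secured by the TIPS ethers, since a free CH2OH would reach the same C7a through an equally five-membered transition state), each alkoxide pairing with its own bromide (the other bromide is para to the carbinol carbon or ten or more atoms away), and cyclisation over intermolecular etherification and β-hydride loss (secured by high dilution and by copper instead of palladium).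

Step 14
Reactants: 24 (the bis-dihydrobenzofuran ester of step 13)
Product: 25 (E)-3-[(2R,3S)-7-methoxy-2-[(2R,3S)-7-methoxy-2-[3-methoxy-4-(triisopropylsilyloxy)phenyl]-3-[(triisopropylsilyloxy)methyl]-2,3-dihydro-1-benzofuran-5-yl]-3-[(triisopropylsilyloxy)methyl]-2,3-dihydro-1-benzofuran-5-yl]prop-2-en-1-ol
Conditions: i-Bu2AlH (3.5 equiv), CH2Cl2, −78 → −20 °C; aq. KNaC4H4O6 (potassium sodium tartrate) work-up
Reagents that add atoms: none
Why: i-Bu2AlH should reduce the enoate 1,2 to the E-allylic alcohol without touching silyl ethers, aryl ethers or the stereocentres.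

Step 15
Reactants: 25 (the tris-silyl ether of step 14)
Product: 26 (E)-3-[(2R,3S)-2-[(2R,3S)-2-(4-hydroxy-3-methoxyphenyl)-3-(hydroxymethyl)-7-methoxy-2,3-dihydro-1-benzofuran-5-yl]-3-(hydroxymethyl)-7-methoxy-2,3-dihydro-1-benzofuran-5-yl]prop-2-en-1-ol (target)
Conditions: Bu4NF (4 equiv), AcOH (4 equiv), THF, 0 °C → rt
Reagents that add atoms: none
Why: fluoride should cleave the aryl and both primary alkyl TIPS ethers; the acetic acid buffer keeps the liberated phenol from opening ring C through a quinone methide, and acid that would ionise the allylic alcohol is avoided.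

**Compound list**

1 | 2-bromo-3-methoxybenzaldehyde | COc1cccc(C=O)c1Br | starting material
2 | methyl (methylthio)methyl sulfoxide | CSCS(C)=O | starting material
3 | 2-bromo-1-methoxy-3-[2-(methylsulfinyl)-2-(methylthio)ethenyl]benzene (E/Z mixture) | COc1cccc(C=C(SC)S(C)=O)c1Br | intermediate
4 | ethyl 2-(2-bromo-3-methoxyphenyl)acetate | CCOC(=O)Cc1cccc(OC)c1Br | intermediate
5 | ethyl 2-[2-bromo-3-methoxy-5-(4,4,5,5-tetramethyl-1,3,2-dioxaborolan-2-yl)phenyl]acetate | CCOC(=O)Cc1cc(B2OC(C)(C)C(C)(C)O2)cc(OC)c1Br | intermediate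
6 | tert-butyl acrylate | C=CC(=O)OC(C)(C)C | starting material
7 | tert-butyl (E)-3-[4-bromo-3-(2-ethoxy-2-oxoethyl)-5-methoxyphenyl]prop-2-enoate | CCOC(=O)Cc1cc(/C=C/C(=O)OC(C)(C)C)cc(OC)c1Br | intermediate
8 | 2-[2-bromo-5-[(E)-3-tert-butoxy-3-oxoprop-1-enyl]-3-methoxyphenyl]acetic acid | OC(=O)Cc1cc(/C=C/C(=O)OC(C)(C)C)cc(OC)c1Br | intermediate
9 | (R)-4-benzyl-1,3-oxazolidin-2-one | O=C1N[C@H](Cc2ccccc2)CO1 | starting material
10 | mixed pivalic anhydride of 8 | CC(C)(C)C(=O)OC(=O)Cc1cc(/C=C/C(=O)OC(C)(C)C)cc(OC)c1Br | intermediate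
11 | (R)-4-benzyl-3-[2-[2-bromo-5-[(E)-3-tert-butoxy-3-oxoprop-1-enyl]-3-methoxyphenyl]acetyl]-1,3-oxazolidin-2-one | O=C(Cc1cc(/C=C/C(=O)OC(C)(C)C)cc(OC)c1Br)N1[C@H](Cc2ccccc2)COC1=O | intermediate
12 | secondary ozonide (1,2,4-trioxolane) of 11 | O=C(Cc1cc(C2OOC(O2)C(=O)OC(C)(C)C)cc(OC)c1Br)N1[C@H](Cc2ccccc2)COC1=O | intermediate
13 | (R)-4-benzyl-3-[2-(2-bromo-5-formyl-3-methoxyphenyl)acetyl]-1,3-oxazolidin-2-one | O=C(Cc1cc(C=O)cc(OC)c1Br)N1[C@H](Cc2ccccc2)COC1=O | intermediate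
14 | dibutylboron Z-enolate of 11 | CCCCB(CCCC)O/C(=C\c1cc(/C=C/C(=O)OC(C)(C)C)cc(OC)c1Br)N1[C@H](Cc2ccccc2)COC1=O | intermediate
15 | (R)-4-benzyl-3-[(2R,3R)-3-[3-[2-[(R)-4-benzyl-2-oxo-1,3-oxazolidin-3-yl]-2-oxoethyl]-4-bromo-5-methoxyphenyl]-2-[2-bromo-5-[(E)-3-tert-butoxy-3-oxoprop-1-enyl]-3-methoxyphenyl]-3-hydroxypropanoyl]-1,3-oxazolidin-2-one | O=C(Cc1cc([C@H](O)[C@@H](c2cc(/C=C/C(=O)OC(C)(C)C)cc(OC)c2Br)C(=O)N2[C@H](Cc3ccccc3)COC2=O)cc(OC)c1Br)N1[C@H](Cc2ccccc2)COC1=O | intermediate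
16 | vanillin | COc1cc(C=O)ccc1O | starting material
17 | 3-methoxy-4-(triisopropylsilyloxy)benzaldehyde | COc1cc(C=O)ccc1O[Si](C(C)C)(C(C)C)C(C)C | intermediate
18 | O-dibutylboryl ether (borinate) of 15 | O=C(Cc1cc([C@H](OB(CCCC)CCCC)[C@@H](c2cc(/C=C/C(=O)OC(C)(C)C)cc(OC)c2Br)C(=O)N2[C@H](Cc3ccccc3)COC2=O)cc(OC)c1Br)N1[C@H](Cc2ccccc2)COC1=O | intermediate
19 | dibutylboron Z-enolate of the arylacetyl imide of 18 | CCCCB(CCCC)O/C(=C\c1cc([C@H](OB(CCCC)CCCC)[C@@H](c2cc(/C=C/C(=O)OC(C)(C)C)cc(OC)c2Br)C(=O)N2[C@H](Cc3ccccc3)COC2=O)cc(OC)c1Br)N1[C@H](Cc2ccccc2)COC1=O | intermediate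
20 | bis(imide), (2R,3R) in the ring A propanoyl unit and (1R,2R) in the ring B hydroxypropyl unit (full name in step 10) | COc1cc([C@H](O)[C@@H](c2cc([C@H](O)[C@@H](c3cc(/C=C/C(=O)OC(C)(C)C)cc(OC)c3Br)C(=O)N3[C@H](Cc4ccccc4)COC3=O)cc(OC)c2Br)C(=O)N2[C@H](Cc3ccccc3)COC2=O)ccc1O[Si](C(C)C)(C(C)C)C(C)C | intermediate
21 | tert-butyl (E)-3-[4-bromo-3-[(1R,2S)-1-[4-bromo-3-[(1R,2S)-1,3-dihydroxy-1-[3-methoxy-4-(triisopropylsilyloxy)phenyl]propan-2-yl]-5-methoxyphenyl]-1,3-dihydroxypropan-2-yl]-5-methoxyphenyl]prop-2-enoate | COc1cc([C@H](O)[C@@H](c2cc([C@H](O)[C@@H](c3cc(/C=C/C(=O)OC(C)(C)C)cc(OC)c3Br)CO)cc(OC)c2Br)CO)ccc1O[Si](C(C)C)(C(C)C)C(C)C | intermediate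
22 | tert-butyl (E)-3-[4-bromo-3-[(1R,2S)-1-[4-bromo-3-[(1R,2S)-1-hydroxy-1-[3-methoxy-4-(triisopropylsilyloxy)phenyl]-3-(triisopropylsilyloxy)propan-2-yl]-5-methoxyphenyl]-1-hydroxy-3-(triisopropylsilyloxy)propan-2-yl]-5-methoxyphenyl]prop-2-enoate | COc1cc([C@H](O)[C@@H](c2cc([C@H](O)[C@@H](c3cc(/C=C/C(=O)OC(C)(C)C)cc(OC)c3Br)CO[Si](C(C)C)(C(C)C)C(C)C)cc(OC)c2Br)CO[Si](C(C)C)(C(C)C)C(C)C)ccc1O[Si](C(C)C)(C(C)C)C(C)C | intermediate
23 | tert-butyl (E)-3-[(2R,3S)-2-[4-bromo-3-[(1R,2S)-1-hydroxy-1-[3-methoxy-4-(triisopropylsilyloxy)phenyl]-3-(triisopropylsilyloxy)propan-2-yl]-5-methoxyphenyl]-7-methoxy-3-[(triisopropylsilyloxy)methyl]-2,3-dihydro-1-benzofuran-5-yl]prop-2-enoate | COc1cc([C@H](O)[C@@H](c2cc([C@@H]3Oc4c(OC)cc(/C=C/C(=O)OC(C)(C)C)cc4[C@H]3CO[Si](C(C)C)(C(C)C)C(C)C)cc(OC)c2Br)CO[Si](C(C)C)(C(C)C)C(C)C)ccc1O[Si](C(C)C)(C(C)C)C(C)C | intermediate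
24 | tert-butyl (E)-3-[(2R,3S)-7-methoxy-2-[(2R,3S)-7-methoxy-2-[3-methoxy-4-(triisopropylsilyloxy)phenyl]-3-[(triisopropylsilyloxy)methyl]-2,3-dihydro-1-benzofuran-5-yl]-3-[(triisopropylsilyloxy)methyl]-2,3-dihydro-1-benzofuran-5-yl]prop-2-enoate | COc1cc([C@@H]2Oc3c(OC)cc([C@@H]4Oc5c(OC)cc(/C=C/C(=O)OC(C)(C)C)cc5[C@H]4CO[Si](C(C)C)(C(C)C)C(C)C)cc3[C@H]2CO[Si](C(C)C)(C(C)C)C(C)C)ccc1O[Si](C(C)C)(C(C)C)C(C)C | intermediate
25 | (E)-3-[(2R,3S)-7-methoxy-2-[(2R,3S)-7-methoxy-2-[3-methoxy-4-(triisopropylsilyloxy)phenyl]-3-[(triisopropylsilyloxy)methyl]-2,3-dihydro-1-benzofuran-5-yl]-3-[(triisopropylsilyloxy)methyl]-2,3-dihydro-1-benzofuran-5-yl]prop-2-en-1-ol | COc1cc([C@@H]2Oc3c(OC)cc([C@@H]4Oc5c(OC)cc(/C=C/CO)cc5[C@H]4CO[Si](C(C)C)(C(C)C)C(C)C)cc3[C@H]2CO[Si](C(C)C)(C(C)C)C(C)C)ccc1O[Si](C(C)C)(C(C)C)C(C)C | intermediate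
26 | (E)-3-[(2R,3S)-2-[(2R,3S)-2-(4-hydroxy-3-methoxyphenyl)-3-(hydroxymethyl)-7-methoxy-2,3-dihydro-1-benzofuran-5-yl]-3-(hydroxymethyl)-7-methoxy-2,3-dihydro-1-benzofuran-5-yl]prop-2-en-1-ol | COc1cc([C@@H]2Oc3c(OC)cc([C@@H]4Oc5c(OC)cc(/C=C/CO)cc5[C@H]4CO)cc3[C@H]2CO)ccc1O | target

**Step count and risks**

Total step count: 15. Longest linear sequence: 14 (steps 1–8 and 10–15; step 9 is a one-step side branch).

Steps most likely to fail:

1. Step 13. The second O-arylation may stall, because the ring B bromide of 22 is para to an alkoxide-bearing carbon and so is the less reactive one; hydrodebromination and intermolecular etherification could then overtake ring closure. Fallback (iterative closure, each bromide still para to its acrylate arm when it reacts): setting out from 11 and 17, the Evans syn aldol of enolate 14 with 17 (conditions of step 8) should give the ring A–ring B aldol adduct F1, LiBH4/MeOH in THF at 0 °C the diol F2, i-Pr3SiCl/imidazole the primary silyl ether F3, and one copper-catalysed O-arylation under the step 13 conditions the dihydrobenzofuran ester F4. Ozonolysis (O3, CH2Cl2, −78 °C; then Me2S) should pass through the secondary ozonide F5 (formed in the flask) to the aldehyde F6, which holds no free hydroxyl. The Evans syn aldol with enolate 14 should then give the adduct F7, LiBH4/MeOH the diol F8 and i-Pr3SiCl/imidazole the silyl ether F9. A second single O-arylation closes ring E and comes back to the route at 24.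

2. Step 10. Enolisation may not stay selective: Bu2BOTf/amine may also enolise the α-aryl imide that already carries the aldol, which opens retro-aldol cleavage and loss of configuration at C2'/C3', and incomplete borylation of the hydroxyl would let it quench the enolate. Fallback (covalent protection instead of capping in the flask, so that only one equivalent of boron triflate is needed): setting out from 15, Et3SiOSO2CF3/2,6-lutidine in CH2Cl2 at −78 °C should give the triethylsilyl ether F10. Bu2BOTf (1.1 equiv)/i-Pr2NEt (1.3 equiv) should convert it into its dibutylboron Z-enolate F11 (formed in the flask), and the aldol with 17 should give the silylated bis(imide) F12. HF·pyridine in THF/pyridine at 0 °C should remove only the triethylsilyl group and come back to the route at 20.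

3. Step 4. Slow transmetalation of the pinacol boronate may lead to protodeboronation and homocoupling, and zerovalent palladium may insert into the C–Br bond. Fallback (halodeboronation, then a classical Mizoroki–Heck reaction): setting out from 5, NaI/TsN(Cl)Na in aqueous THF should give the aryl iodide F13. Pd(OAc)2, Bu4NCl, NaHCO3, DMF, 60 °C with 6 should then couple at the unhindered C–I bond only and come back to the route at 7.

**Further compounds**

F1 | step 13 | (R)-4-benzyl-3-[(2R,3R)-2-[2-bromo-5-[(E)-3-tert-butoxy-3-oxoprop-1-enyl]-3-methoxyphenyl]-3-hydroxy-3-[3-methoxy-4-(triisopropylsilyloxy)phenyl]propanoyl]-1,3-oxazolidin-2-one | COc1cc([C@H](O)[C@@H](c2cc(/C=C/C(=O)OC(C)(C)C)cc(OC)c2Br)C(=O)N2[C@H](Cc3ccccc3)COC2=O)ccc1O[Si](C(C)C)(C(C)C)C(C)C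
F2 | step 13 | tert-butyl (E)-3-[4-bromo-3-[(1R,2S)-1,3-dihydroxy-1-[3-methoxy-4-(triisopropylsilyloxy)phenyl]propan-2-yl]-5-methoxyphenyl]prop-2-enoate | COc1cc([C@H](O)[C@@H](c2cc(/C=C/C(=O)OC(C)(C)C)cc(OC)c2Br)CO)ccc1O[Si](C(C)C)(C(C)C)C(C)C
F3 | step 13 | tert-butyl (E)-3-[4-bromo-3-[(1R,2S)-1-hydroxy-1-[3-methoxy-4-(triisopropylsilyloxy)phenyl]-3-(triisopropylsilyloxy)propan-2-yl]-5-methoxyphenyl]prop-2-enoate | COc1cc([C@H](O)[C@@H](c2cc(/C=C/C(=O)OC(C)(C)C)cc(OC)c2Br)CO[Si](C(C)C)(C(C)C)C(C)C)ccc1O[Si](C(C)C)(C(C)C)C(C)C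
F4 | step 13 | tert-butyl (E)-3-[(2R,3S)-7-methoxy-2-[3-methoxy-4-(triisopropylsilyloxy)phenyl]-3-[(triisopropylsilyloxy)methyl]-2,3-dihydro-1-benzofuran-5-yl]prop-2-enoate | COc1cc([C@@H]2Oc3c(OC)cc(/C=C/C(=O)OC(C)(C)C)cc3[C@H]2CO[Si](C(C)C)(C(C)C)C(C)C)ccc1O[Si](C(C)C)(C(C)C)C(C)C
F5 | step 13 | secondary ozonide (1,2,4-trioxolane) of F4 | COc1cc([C@@H]2Oc3c(OC)cc(C4OOC(O4)C(=O)OC(C)(C)C)cc3[C@H]2CO[Si](C(C)C)(C(C)C)C(C)C)ccc1O[Si](C(C)C)(C(C)C)C(C)C
F6 | step 13 | (2R,3S)-7-methoxy-2-[3-methoxy-4-(triisopropylsilyloxy)phenyl]-3-[(triisopropylsilyloxy)methyl]-2,3-dihydro-1-benzofuran-5-carbaldehyde | COc1cc([C@@H]2Oc3c(OC)cc(C=O)cc3[C@H]2CO[Si](C(C)C)(C(C)C)C(C)C)ccc1O[Si](C(C)C)(C(C)C)C(C)C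
F7 | step 13 | (R)-4-benzyl-3-[(2R,3R)-2-[2-bromo-5-[(E)-3-tert-butoxy-3-oxoprop-1-enyl]-3-methoxyphenyl]-3-hydroxy-3-[(2R,3S)-7-methoxy-2-[3-methoxy-4-(triisopropylsilyloxy)phenyl]-3-[(triisopropylsilyloxy)methyl]-2,3-dihydro-1-benzofuran-5-yl]propanoyl]-1,3-oxazolidin-2-one | COc1cc([C@@H]2Oc3c(OC)cc([C@H](O)[C@@H](c4cc(/C=C/C(=O)OC(C)(C)C)cc(OC)c4Br)C(=O)N4[C@H](Cc5ccccc5)COC4=O)cc3[C@H]2CO[Si](C(C)C)(C(C)C)C(C)C)ccc1O[Si](C(C)C)(C(C)C)C(C)C
F8 | step 13 | tert-butyl (E)-3-[4-bromo-3-[(1R,2S)-1,3-dihydroxy-1-[(2R,3S)-7-methoxy-2-[3-methoxy-4-(triisopropylsilyloxy)phenyl]-3-[(triisopropylsilyloxy)methyl]-2,3-dihydro-1-benzofuran-5-yl]propan-2-yl]-5-methoxyphenyl]prop-2-enoate | COc1cc([C@@H]2Oc3c(OC)cc([C@H](O)[C@@H](c4cc(/C=C/C(=O)OC(C)(C)C)cc(OC)c4Br)CO)cc3[C@H]2CO[Si](C(C)C)(C(C)C)C(C)C)ccc1O[Si](C(C)C)(C(C)C)C(C)C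
F9 | step 13 | tert-butyl (E)-3-[4-bromo-3-[(1R,2S)-1-hydroxy-1-[(2R,3S)-7-methoxy-2-[3-methoxy-4-(triisopropylsilyloxy)phenyl]-3-[(triisopropylsilyloxy)methyl]-2,3-dihydro-1-benzofuran-5-yl]-3-(triisopropylsilyloxy)propan-2-yl]-5-methoxyphenyl]prop-2-enoate | COc1cc([C@@H]2Oc3c(OC)cc([C@H](O)[C@@H](c4cc(/C=C/C(=O)OC(C)(C)C)cc(OC)c4Br)CO[Si](C(C)C)(C(C)C)C(C)C)cc3[C@H]2CO[Si](C(C)C)(C(C)C)C(C)C)ccc1O[Si](C(C)C)(C(C)C)C(C)C
F10 | step 10 | triethylsilyl ether of 15 | O=C(Cc1cc([C@H](O[Si](CC)(CC)CC)[C@@H](c2cc(/C=C/C(=O)OC(C)(C)C)cc(OC)c2Br)C(=O)N2[C@H](Cc3ccccc3)COC2=O)cc(OC)c1Br)N1[C@H](Cc2ccccc2)COC1=O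
F11 | step 10 | dibutylboron Z-enolate of the arylacetyl imide of F10 | CCCCB(CCCC)O/C(=C\c1cc([C@H](O[Si](CC)(CC)CC)[C@@H](c2cc(/C=C/C(=O)OC(C)(C)C)cc(OC)c2Br)C(=O)N2[C@H](Cc3ccccc3)COC2=O)cc(OC)c1Br)N1[C@H](Cc2ccccc2)COC1=O
F12 | step 10 | mono-triethylsilyl ether of 20 (silyl group on the ring B carbinol oxygen) | COc1cc([C@H](O)[C@@H](c2cc([C@H](O[Si](CC)(CC)CC)[C@@H](c3cc(/C=C/C(=O)OC(C)(C)C)cc(OC)c3Br)C(=O)N3[C@H](Cc4ccccc4)COC3=O)cc(OC)c2Br)C(=O)N2[C@H](Cc3ccccc3)COC2=O)ccc1O[Si](C(C)C)(C(C)C)C(C)C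
F13 | step 4 | ethyl 2-(2-bromo-5-iodo-3-methoxyphenyl)acetate | CCOC(=O)Cc1cc(I)cc(OC)c1Br
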